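**Strategy.** The ring (C1 ketone, C2–Br, C3–H, C4 carbinol, C5 alkylidene carbon) is cut into a C5–C1–C2 ketone unit and a vicinal C3–C4 unit at the α-ketoaldehyde oxidation level, exploiting that C2 and C5 flank the C1 carbonyl. In one flask the γ-lithiated acetonylidene phosphorane adds to the C4 ketone of a keto aminal (the aldehyde masked in a temporary proline-derived diazabicycle that enforces ketone-before-aldehyde reactivity and sets the carbinol configuration); acid then frees the aldehyde and the ylide closes the ring by intramolecular Wittig reaction, forming C4–C5 and C2=C3. Bromination, C5 allylation and a kinetic selenoxide syn-elimination complete the (Z)-dienylidene.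

Key step: step 3

Remark on locants: C1–C5 in the explanations are the ring carbons numbered from the ketone as above; compound names use IUPAC locants.

Assumption: the enolate-type nucleophile attacks the magnesium-chelated keto aminal on the same face as Grignard reagents do (chelate model); if the opposite sense were found, the enantiomeric diamine from D-proline would be used with no other change.

**Step 1**
Reactants: 1 monomethyl azelate
Product: 3 methyl 10-diazo-9-oxodecanoate, via acid chloride 2 (not isolated)
Conditions: (COCl)2, cat. DMF, CH2Cl2, 0 °C → rt; then TMSCHN2, THF–MeCN, 0 °C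
Reagents that add atoms: trimethylsilyldiazomethane, C[Si](C)(C)C=[N+]=[N-]
Why: Acid chloride formation followed by acylation of the diazoalkane (Arndt–Eistert-type diazoketone synthesis) adds the future C3 carbon while the methyl ester stays inert.

**Step 2**
Reactants: 3 methyl 10-diazo-9-oxodecanoate; 4 (S)-2-(anilinomethyl)pyrrolidine
Product: 6 methyl 9-oxo-9-[(2R,5S)-3-phenyl-1,3-diazabicyclo[3.3.0]octan-2-yl]nonanoate (acyl group exo; cis to H-5), via keto aldehyde 5 (not isolated)
Conditions: DMDO, acetone, 0 °C; evaporate; then 4, CH2Cl2, 4 Å MS, rt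
Reagents that add atoms: dimethyldioxirane, CC1(C)OO1
Why: Dioxirane oxidation of the α-diazo ketone gives the α-ketoaldehyde under neutral conditions, and the diamine condenses only with the aldehyde (aminal formation) to give, under thermodynamic control by the proline-derived centre, the cis-fused aminal with the acyl group on the convex face.

**Step 3**
Reactants: 6 methyl 9-oxo-9-[(2R,5S)-3-phenyl-1,3-diazabicyclo[3.3.0]octan-2-yl]nonanoate; 7 1-(triphenyl-λ5-phosphanylidene)propan-2-one
Product: 11 methyl 8-[(1R)-1-hydroxy-4-oxocyclopent-2-en-1-yl]octanoate, via lithiated ylide 8 (not isolated), via aminal carbinol 9 (not isolated), via hydroxy aldehyde ylide 10 (not isolated)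
Conditions: 7, n-BuLi, THF, −78 °C; add 6·MgBr2·OEt2, −78 → −40 °C; 2% aq HCl, 0 °C; then NaHCO3 to pH 8, CH2Cl2, rt
Reagents that add atoms: none
Why: The γ-lithiated ylide (nucleophilic at C5, ylide carbon C2 untouched) adds aldol-wise to the C4 ketone of 6, which is held in a magnesium chelate between the carbonyl oxygen and the pyrrolidine nitrogen of the rigid cis-fused aminal, so attack on the exposed face should set the (R)-carbinol as Grignard reagents do with this auxiliary. Dilute acid then hydrolyses the aminal (freeing the C3 aldehyde and the recoverable diamine) and protonates the ylide, and at pH 8 the acyl-stabilised ylide re-forms while the diamine stays protonated. Intramolecular Wittig olefination (5-(enolendo)-exo-trig attack of ylide carbon C2 on the aldehyde, oxaphosphetane, loss of Ph3PO) closes the cyclopentenone, and the ring enforces the cis C2=C3 geometry. The closest known reaction types are chelation-controlled additions to proline-derived keto aminals, γ-functionalisation of acylmethylene-phosphorane anions and Wittig cyclopentenone annulations. The step needs ketone-before-aldehyde reactivity (secured by the aminal mask), C5 rather than C2 or the chain α-CH2 as nucleophile (secured by the preformed γ-anion) and survival of the tertiary alcohol (secured by the near-neutral ring closure, which cannot dehydrate it).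

**Step 4**
Reactants: 11 methyl 8-[(1R)-1-hydroxy-4-oxocyclopent-2-en-1-yl]octanoate
Product: 13 methyl 8-[(1R)-3-bromo-1-hydroxy-4-oxocyclopent-2-en-1-yl]octanoate, via dibromide 12 (not isolated)
Conditions: Br2, CH2Cl2, 0 °C; then Et3N, 0 °C → rt
Reagents that add atoms: bromine, BrBr
Why: Addition of Br2 across the enone and base-induced E1cB loss of HBr (α-bromination of an enone by addition–elimination) leaves bromine on C2 because only the C2 proton is acidified by the carbonyl, and C4 is untouched.

**Step 5**
Reactants: 13 methyl 8-[(1R)-3-bromo-1-hydroxy-4-oxocyclopent-2-en-1-yl]octanoate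
Product: 14 methyl 8-[(1R)-3-bromo-4-oxo-1-(trimethylsilyloxy)cyclopent-2-en-1-yl]octanoate
Conditions: TMS-imidazole, CH2Cl2, rt
Reagents that add atoms: N-(trimethylsilyl)imidazole, C[Si](C)(C)n1ccnc1
Why: Neutral silyl transfer caps the tertiary alcohol (silyl ether protection) so that no C4 alkoxide can trigger retro-aldol ring opening and racemisation in the enolate steps.

**Step 6**
Reactants: 14 methyl 8-[(1R)-3-bromo-4-oxo-1-(trimethylsilyloxy)cyclopent-2-en-1-yl]octanoate; 15 (E)-1-bromopent-2-ene
Product: 17 methyl 8-[(1R)-3-bromo-4-oxo-5-[(2E)-pent-2-en-1-yl]-1-(trimethylsilyloxy)cyclopent-2-en-1-yl]octanoate (C5 epimers), via lithium enolate 16 (not isolated)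
Conditions: LDA, THF, −78 °C; then 15, DMPU, −78 → −30 °C
Reagents that add atoms: none
Why: Kinetic deprotonation at the only enolisable ring position gives the cross-conjugated lithium dienolate, which is C-alkylated by the primary allylic bromide at C5 (SN2 enolate alkylation) with the E-alkene carried in unchanged; the new C5 centre is erased in step 7.

**Step 7**
Reactants: 17 methyl 8-[(1R)-3-bromo-4-oxo-5-[(2E)-pent-2-en-1-yl]-1-(trimethylsilyloxy)cyclopent-2-en-1-yl]octanoate
Product: 22 methyl 8-[(1S,5Z)-3-bromo-1-hydroxy-4-oxo-5-[(2E)-pent-2-en-1-ylidene]cyclopent-2-en-1-yl]octanoate, via lithium enolate 18 (not isolated), via selenide 19 (not isolated), via selenoxide 20 (not isolated), via silyl dienone 21 (not isolated)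
Conditions: LDA, THF, −78 °C; PhSeBr; then 30% H2O2, pyridine, CH2Cl2, 0 °C → rt; then 1 M HCl, THF, 0 °C
Reagents that add atoms: none
Why: In this α-selenenylation/oxidation dehydrogenation the selenoxide can only take a side-chain allylic hydrogen (C4 carries none) in a five-membered syn-elimination transition state in which the vinyl group turns away from the quaternary C4, which should give the (Z)-alkylidene (chain syn to C=O) under kinetic control, after which dilute acid removes the TMS group.

**Compound list**
1 | monomethyl azelate (9-methoxy-9-oxononanoic acid) | COC(=O)CCCCCCCC(=O)O | starting material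
2 | methyl 9-chloro-9-oxononanoate | COC(=O)CCCCCCCC(=O)Cl | intermediate
3 | methyl 10-diazo-9-oxodecanoate | COC(=O)CCCCCCCC(=O)C=[N+]=[N-] | intermediate
4 | (S)-2-(anilinomethyl)pyrrolidine [(S)-N-(pyrrolidin-2-ylmethyl)aniline] | C1C[C@H](NC1)CNc1ccccc1 | starting material
5 | methyl 9,10-dioxodecanoate | COC(=O)CCCCCCCC(=O)C=O | intermediate
6 | methyl 9-oxo-9-[(2R,5S)-3-phenyl-1,3-diazabicyclo[3.3.0]octan-2-yl]nonanoate (acyl exo; cis to H-5) | COC(=O)CCCCCCCC(=O)[C@H]1N(c3ccccc3)C[C@@H]2CCCN12 | intermediate
7 | 1-(triphenyl-λ5-phosphanylidene)propan-2-one (acetonylidenetriphenylphosphorane) | CC(=O)C=P(c1ccccc1)(c1ccccc1)c1ccccc1 | starting material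
8 | γ-lithiated ylide (lithium enolate of 7) | [Li]OC(=C)C=P(c1ccccc1)(c1ccccc1)c1ccccc1 | intermediate
9 | methyl (9R)-9-hydroxy-11-oxo-9-[(2R,5S)-3-phenyl-1,3-diazabicyclo[3.3.0]octan-2-yl]-12-(triphenyl-λ5-phosphanylidene)dodecanoate | COC(=O)CCCCCCC[C@@](O)(CC(=O)C=P(c1ccccc1)(c1ccccc1)c1ccccc1)[C@H]2N(c3ccccc3)C[C@@H]4CCCN24 | intermediate
10 | methyl (9R)-9-formyl-9-hydroxy-11-oxo-12-(triphenyl-λ5-phosphanylidene)dodecanoate | COC(=O)CCCCCCC[C@@](O)(CC(=O)C=P(c1ccccc1)(c1ccccc1)c1ccccc1)C=O | intermediate
11 | methyl 8-[(1R)-1-hydroxy-4-oxocyclopent-2-en-1-yl]octanoate | C1C(=O)C=C[C@@]1(O)CCCCCCCC(=O)OC | intermediate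
12 | methyl 8-[(1R)-2,3-dibromo-1-hydroxy-4-oxocyclopentyl]octanoate (trans-dibromide, diastereomer mixture) | C1C(=O)C(Br)C(Br)[C@@]1(O)CCCCCCCC(=O)OC | intermediate
13 | methyl 8-[(1R)-3-bromo-1-hydroxy-4-oxocyclopent-2-en-1-yl]octanoate | C1C(=O)C(Br)=C[C@@]1(O)CCCCCCCC(=O)OC | intermediate
14 | methyl 8-[(1R)-3-bromo-4-oxo-1-(trimethylsilyloxy)cyclopent-2-en-1-yl]octanoate | C1C(=O)C(Br)=C[C@@]1(O[Si](C)(C)C)CCCCCCCC(=O)OC | intermediate
15 | (E)-1-bromopent-2-ene | CC/C=C/CBr | starting material
16 | lithium enolate of 14 | C1=C(O[Li])C(Br)=C[C@@]1(O[Si](C)(C)C)CCCCCCCC(=O)OC | intermediate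
17 | methyl 8-[(1R)-3-bromo-4-oxo-5-[(2E)-pent-2-en-1-yl]-1-(trimethylsilyloxy)cyclopent-2-en-1-yl]octanoate (C5 epimers) | CC/C=C/CC1C(=O)C(Br)=C[C@@]1(O[Si](C)(C)C)CCCCCCCC(=O)OC | intermediate
18 | lithium enolate of 17 | CC/C=C/CC1=C(O[Li])C(Br)=C[C@@]1(O[Si](C)(C)C)CCCCCCCC(=O)OC | intermediate
19 | methyl 8-[(1S)-3-bromo-4-oxo-5-[(2E)-pent-2-en-1-yl]-5-(phenylselanyl)-1-(trimethylsilyloxy)cyclopent-2-en-1-yl]octanoate (C5 epimers) | CC/C=C/CC1([Se]c2ccccc2)C(=O)C(Br)=C[C@@]1(O[Si](C)(C)C)CCCCCCCC(=O)OC | intermediate
20 | selenoxide of 19 | CC/C=C/CC1([Se](=O)c2ccccc2)C(=O)C(Br)=C[C@@]1(O[Si](C)(C)C)CCCCCCCC(=O)OC | intermediate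
21 | methyl 8-[(1S,5Z)-3-bromo-4-oxo-5-[(2E)-pent-2-en-1-ylidene]-1-(trimethylsilyloxy)cyclopent-2-en-1-yl]octanoate | CC/C=C/C=C1\C(=O)C(Br)=C[C@@]1(O[Si](C)(C)C)CCCCCCCC(=O)OC | intermediate
22 | methyl 8-[(1S,5Z)-3-bromo-1-hydroxy-4-oxo-5-[(2E)-pent-2-en-1-ylidene]cyclopent-2-en-1-yl]octanoate | CC/C=C/C=C1\C(=O)C(Br)=C[C@@]1(O)CCCCCCCC(=O)OC | target

**Totals**
Total step count: 7. Longest linear sequence: 7 steps (1 → 22).

**Steps most likely to fail**

Step 3 (key step). The enolate-type nucleophile may enolise the hindered keto aminal instead of adding, may add with poor facial discrimination, or the aldolate may revert on warming. The fallback sets out from 6 and comes back at 11. Addition of 2-methylallylmagnesium chloride, a true Grignard reagent and therefore the nucleophile class for which chelation control by this aminal is established, should give methallyl carbinol aminal F1. Hydrolysis with 2% HCl should release hydroxy aldehyde F2 and the diamine. Ozonolysis (O3, CH2Cl2, −78 °C; Me2S) of the 1,1-disubstituted alkene should give keto aldehyde F3. Its only productive enolate (the methyl ketone CH3) should close onto the aldehyde in an intramolecular aldol condensation (dibenzylammonium trifluoroacetate, benzene, 50 °C) to give 11. The two ring bonds are then made in separate operations.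

Step 7. Deprotonation at the congested tertiary α′-carbon may be slow (ester enolisation competing), or the geometric preference of the syn-elimination may erode.

Step 6. O-alkylation, double alkylation or SN2′ attack may compete with the wanted C-alkylation next to the quaternary centre. The fallback sets out from 14 and comes back at 21. The lithium enolate 16 is added to (E)-pent-2-enal (THF, −78 °C) to give aldol adduct F4. Mesylation (MsCl, Et3N, CH2Cl2, 0 °C) gives mesylate F5, which should eliminate by E1cB to 21 together with its (5E)-isomer F6. Irradiation of F6 (365 nm) should set up an E/Z photostationary mixture from which 21 is separated and F6 recycled. Desilylation as in step 7 then gives 22.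

**Further compounds**
F1 | step 3 | methyl (9R)-9-hydroxy-11-methyl-9-[(2R,5S)-3-phenyl-1,3-diazabicyclo[3.3.0]octan-2-yl]dodec-11-enoate | COC(=O)CCCCCCC[C@@](O)(CC(C)=C)[C@H]1N(c3ccccc3)C[C@@H]2CCCN12
F2 | step 3 | methyl (9R)-9-formyl-9-hydroxy-11-methyldodec-11-enoate | COC(=O)CCCCCCC[C@@](O)(CC(C)=C)C=O
F3 | step 3 | methyl (9R)-9-formyl-9-hydroxy-11-oxododecanoate | COC(=O)CCCCCCC[C@@](O)(CC(C)=O)C=O
F4 | step 6 | methyl 8-[(1R)-3-bromo-5-[(2E)-1-hydroxypent-2-en-1-yl]-4-oxo-1-(trimethylsilyloxy)cyclopent-2-en-1-yl]octanoate (diastereomer mixture) | CC/C=C/C(O)C1C(=O)C(Br)=C[C@@]1(O[Si](C)(C)C)CCCCCCCC(=O)OC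
F5 | step 6 | methanesulfonate of F4 | CC/C=C/C(OS(C)(=O)=O)C1C(=O)C(Br)=C[C@@]1(O[Si](C)(C)C)CCCCCCCC(=O)OC
F6 | step 6 | methyl 8-[(1S,5E)-3-bromo-4-oxo-5-[(2E)-pent-2-en-1-ylidene]-1-(trimethylsilyloxy)cyclopent-2-en-1-yl]octanoate | CC/C=C/C=C1/C(=O)C(Br)=C[C@@]1(O[Si](C)(C)C)CCCCCCCC(=O)OC
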